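## Retrosynthetic overview

1. The furanone ring is made last: target ⇐ transannular 5-endo-dig oxa-Michael of the ten-membered α′-hydroxy ynone 21 ⇐ carbocycle closed at C1–C2 by intramolecular Nozaki–Hiyama–Kishi alkynylation of iodoalkyne α-hydroxy aldehyde 19.
2. C6 tiglate by acylation of syn alcohol 14; the C6–C7 bond and the C6/C7 stereocentres by a proposed syn-selective salen–chromium allylation of enynal 12 with bromomethyl butenolide 10.
3. 10 ⇐ α-methylene-γ-butyrolactone 8 (bromination/dehydrobromination); lactone ring and C8 by catalytic asymmetric 2-(alkoxycarbonyl)allylation of aldehyde 4 with 5.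
4. 4 (C8–C10, C1, C14, with the C10 quaternary centre) from (S)-citramalic acid; C2–C6 and C15 with the Z alkene from (2Z)-3-methylpent-2-en-4-yn-1-ol.
5. Order of ring formation: γ-lactone → ten-membered carbocycle → 3(2H)-furanone.

Assumption: atom labels C1–C15 follow germacrane numbering of the target (C1 ketone, C2=C3 enol ether, C4=C5 alkene with C15 methyl, C6 tiglate carbon, C7/C8 lactone ring fusion, C10 quaternary carbon with C14 methyl, C11=C13 exocyclic methylene, C12 lactone carbonyl), and compounds 1, 5, 11 and 15 are taken as catalogue chemicals.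

## Route

Step 1
Reactants: 1 (2S)-2-hydroxy-2-methylbutanedioic acid [(S)-citramalic acid]
Product: 2 (2S)-2-methylbutane-1,2,4-triol
Conditions: BH3·SMe2, B(OMe)3, THF, 0 °C → rt; MeOH quench
Reagents that add atoms: none
Why: Borane reduction of both carboxylic acids to primary alcohols does not touch the C10 tertiary carbinol, which comes unchanged (S) from the chiral pool.

Step 2
Reactants: 2 (2S)-2-methylbutane-1,2,4-triol
Product: 3 2-[(4S)-2,2,4-trimethyl-1,3-dioxolan-4-yl]ethan-1-ol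
Conditions: 2,2-dimethoxypropane, p-TsOH·H2O (cat.), acetone, rt
Reagents that add atoms: 2,2-dimethoxypropane COC(C)(C)OC
Why: Acid-catalysed transacetalisation gives the thermodynamically preferred five-membered 1,2-acetonide, masking the C1 and C10 hydroxyls and leaving the C8 alcohol free.

Step 3
Reactants: 3 2-[(4S)-2,2,4-trimethyl-1,3-dioxolan-4-yl]ethan-1-ol
Product: 4 2-[(4S)-2,2,4-trimethyl-1,3-dioxolan-4-yl]acetaldehyde
Conditions: 2-iodoxybenzoic acid, EtOAc, 75 °C
Reagents that add atoms: none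
Why: Hypervalent-iodine oxidation of the primary alcohol to the aldehyde runs under neutral conditions, so the acetonide survives and the β-alkoxy aldehyde does not eliminate.

Step 4
Reactants: 4 2-[(4S)-2,2,4-trimethyl-1,3-dioxolan-4-yl]acetaldehyde; 5 methyl 2-(bromomethyl)prop-2-enoate
Product: 8 (5R)-3-methylidene-5-{[(4S)-2,2,4-trimethyl-1,3-dioxolan-4-yl]methyl}oxolan-2-one, via trimethylsilyl ether 6 (not isolated), via hydroxy ester 7 (not isolated)
Conditions: CrCl2 (10 mol %), chiral 3,6-di-tert-butyl-1,8-bis(4-isopropyl-4,5-dihydrooxazol-2-yl)carbazole ligand (12 mol %; the enantiomer that directs allyl transfer to the Re face of the aldehyde), Mn powder, iPr2NEt (30 mol %), Me3SiCl, THF, rt; then aq citric acid, THF, 0 °C; then p-TsOH (5 mol %), CH2Cl2, rt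
Reagents that add atoms: chlorotrimethylsilane C[Si](C)(C)Cl (its atoms stay only in 6)
Why: Catalytic asymmetric Nozaki–Hiyama–Kishi 2-(alkoxycarbonyl)allylation (Mn as reductant, Me3SiCl for turnover) delivers the allyl unit to the Re face of 4 and so sets C8 (5R in 8; the C8 epimer is a separable diastereomer), and mild acid then removes the silyl group and closes the α-methylene-γ-butyrolactone by lactonisation.

Step 5
Reactants: 8 (5R)-3-methylidene-5-{[(4S)-2,2,4-trimethyl-1,3-dioxolan-4-yl]methyl}oxolan-2-one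
Product: 10 (5S)-3-(bromomethyl)-5-{[(4S)-2,2,4-trimethyl-1,3-dioxolan-4-yl]methyl}furan-2(5H)-one, via dibromide 9 (not isolated)
Conditions: Br2, CH2Cl2, 0 °C; then Et3N, −20 → 0 °C
Reagents that add atoms: bromine BrBr
Why: Bromine addition to the exocyclic alkene followed by amine-induced E2 loss of HBr toward the ring CH2 (bromination–dehydrobromination) gives the conjugated endocyclic butenolide with the allylic bromide on C13, while C8 is not involved (its descriptor changes to S only through the CIP priorities).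

Step 6
Reactants: 11 (2Z)-3-methylpent-2-en-4-yn-1-ol
Product: 12 (2Z)-3-methylpent-2-en-4-ynal
Conditions: TEMPO (2,2,6,6-tetramethylpiperidin-1-oxyl, 10 mol %), PhI(OAc)2, CH2Cl2, rt; used as a solution
Reagents that add atoms: none
Why: Oxoammonium (TEMPO) oxidation of the allylic alcohol stops at the aldehyde under conditions that are neither acidic nor basic, which keeps the Z alkene of the commercial enynol intact.

Step 7
Reactants: 10 (5S)-3-(bromomethyl)-5-{[(4S)-2,2,4-trimethyl-1,3-dioxolan-4-yl]methyl}furan-2(5H)-one; 12 (2Z)-3-methylpent-2-en-4-ynal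
Product: 14 (4S,5S)-4-[(1S,2Z)-1-hydroxy-3-methylpent-2-en-4-yn-1-yl]-3-methylidene-5-{[(4S)-2,2,4-trimethyl-1,3-dioxolan-4-yl]methyl}oxolan-2-one, via trimethylsilyl ether 13 (not isolated)
Conditions: CrCl3 (10 mol %), Mn powder (3 equiv), N,N′-bis(3,5-di-tert-butylsalicylidene)ethane-1,2-diamine (H2salen′, 12 mol %), Et3N (25 mol %), Me3SiCl (1.5 equiv), MeCN, rt, slow addition of 10; then aq citric acid, THF, 0 °C
Reagents that add atoms: chlorotrimethylsilane C[Si](C)(C)Cl (its atoms stay only in 13)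
Why: Proposed new method: a salen–chromium-catalysed Nozaki–Hiyama allylation that uses a butenolide-embedded 2-carbonylallyl bromide, in which Mn reduces the complex CrCl(salen′) to divalent chromium, this takes up the allylic carbon–bromine bond of 10 to give a C13-bound allyl trivalent chromium species whose salen ligand blocks every cis coordination site, so the aldehyde cannot enter a closed chair and is attacked through an open antiperiplanar SE2′ transition state while activated by an external Lewis acid (Mn salt or silyl cation); C7 bonds to the aldehyde on the ring face anti to the C8 side chain (7,8-trans) and the open transition state gives syn topicity between the C6 carbinol and C8 (C6 S, C7 with the target configuration), Me3SiCl silylating the alkoxide to turn the catalyst over and to prevent translactonisation; the closest known reaction types are the syn-selective salen–chromium-catalysed crotylation of aldehydes with crotyl bromide and, with the opposite anti outcome through a closed chair, stoichiometric CrCl2- or Zn-mediated Barbier additions of 3-(bromomethyl)butenolides.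

Step 8
Reactants: 14 (4S,5S)-4-[(1S,2Z)-1-hydroxy-3-methylpent-2-en-4-yn-1-yl]-3-methylidene-5-{[(4S)-2,2,4-trimethyl-1,3-dioxolan-4-yl]methyl}oxolan-2-one; 15 (2E)-2-methylbut-2-enoyl chloride (tigloyl chloride)
Product: 16 (1S,2Z)-3-methyl-1-[(2S,3R)-4-methylidene-5-oxo-2-{[(4S)-2,2,4-trimethyl-1,3-dioxolan-4-yl]methyl}oxolan-3-yl]pent-2-en-4-yn-1-yl (2E)-2-methylbut-2-enoate
Conditions: pyridine, DMAP (10 mol %), CH2Cl2, 0 °C → rt
Reagents that add atoms: none
Why: DMAP-catalysed acylation of the secondary alcohol with the acid chloride (esterification) proceeds with retention at C6, and pyridine as the only base avoids ketene-type deconjugation of the tigloyl unit.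

Step 9
Reactants: 16 (1S,2Z)-3-methyl-1-[(2S,3R)-4-methylidene-5-oxo-2-{[(4S)-2,2,4-trimethyl-1,3-dioxolan-4-yl]methyl}oxolan-3-yl]pent-2-en-4-yn-1-yl (2E)-2-methylbut-2-enoate
Product: 17 (1S,2Z)-5-iodo-3-methyl-1-[(2S,3R)-4-methylidene-5-oxo-2-{[(4S)-2,2,4-trimethyl-1,3-dioxolan-4-yl]methyl}oxolan-3-yl]pent-2-en-4-yn-1-yl (2E)-2-methylbut-2-enoate
Conditions: N-iodosuccinimide, AgNO3 (10 mol %), acetone, rt, dark
Reagents that add atoms: N-iodosuccinimide O=C1CCC(=O)N1I
Why: Silver-catalysed electrophilic iodination of the terminal alkyne (via the silver acetylide) gives the 1-iodoalkyne needed for chromium insertion and leaves the esters, lactone and acetonide untouched.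

Step 10
Reactants: 17 (1S,2Z)-5-iodo-3-methyl-1-[(2S,3R)-4-methylidene-5-oxo-2-{[(4S)-2,2,4-trimethyl-1,3-dioxolan-4-yl]methyl}oxolan-3-yl]pent-2-en-4-yn-1-yl (2E)-2-methylbut-2-enoate
Product: 18 (1S,2Z)-1-{(2S,3R)-2-[(2S)-2,3-dihydroxy-2-methylpropyl]-4-methylidene-5-oxooxolan-3-yl}-5-iodo-3-methylpent-2-en-4-yn-1-yl (2E)-2-methylbut-2-enoate
Conditions: AcOH/H2O (4:1), 40 °C
Reagents that add atoms: none
Why: Acid-catalysed hydrolysis of the terminal acetonide (acetal cleavage) frees the C1 primary and C10 tertiary alcohols under conditions too mild to hydrolyse or ionise the allylic tiglate.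

Step 11
Reactants: 18 (1S,2Z)-1-{(2S,3R)-2-[(2S)-2,3-dihydroxy-2-methylpropyl]-4-methylidene-5-oxooxolan-3-yl}-5-iodo-3-methylpent-2-en-4-yn-1-yl (2E)-2-methylbut-2-enoate
Product: 19 (1S,2Z)-1-{(2S,3R)-2-[(2S)-2-hydroxy-2-methyl-3-oxopropyl]-4-methylidene-5-oxooxolan-3-yl}-5-iodo-3-methylpent-2-en-4-yn-1-yl (2E)-2-methylbut-2-enoate
Conditions: 2-iodoxybenzoic acid, DMSO/THF, rt
Reagents that add atoms: none
Why: 2-Iodoxybenzoic acid oxidises only the primary alcohol (the tertiary C10 alcohol cannot be oxidised and this oxidant does not cleave 1,2-diols), giving the α-hydroxy aldehyde without touching C10.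

Step 12
Reactants: 19 (1S,2Z)-1-{(2S,3R)-2-[(2S)-2-hydroxy-2-methyl-3-oxopropyl]-4-methylidene-5-oxooxolan-3-yl}-5-iodo-3-methylpent-2-en-4-yn-1-yl (2E)-2-methylbut-2-enoate
Product: 20 (4Z,6S,7R,8S,10S)-1,10-dihydroxy-6-[(2E)-2-methylbut-2-enoyloxy]germacra-4,11(13)-dien-2-yn-12,8-olide (both C1 epimers)
Conditions: CrCl2 (8 equiv), NiCl2 (1 mol %), THF, rt, 2 mM, syringe-pump addition of 19
Reagents that add atoms: none
Why: Intramolecular Nozaki–Hiyama–Kishi alkynylation, in which divalent chromium inserts into the carbon–iodine bond and the alkynylchromium adds to the C1 aldehyde under high dilution, closes the ten-membered carbocycle with the Z alkene and the trans-fused lactone holding the chain ends close; the new C1 carbinol centre is destroyed in the next step, so its configuration does not matter.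

Step 13
Reactants: 20 (4Z,6S,7R,8S,10S)-1,10-dihydroxy-6-[(2E)-2-methylbut-2-enoyloxy]germacra-4,11(13)-dien-2-yn-12,8-olide
Product: 22 (4Z,6S,7R,8S,10S)-3,10-epoxy-6-[(2E)-2-methylbut-2-enoyloxy]-1-oxogermacra-2,4,11(13)-trien-12,8-olide (target CNP0293168.2), via ynone 21 (not isolated)
Conditions: 2-iodoxybenzoic acid, DMSO, rt; then Ph3PAuNTf2 (5 mol %), CH2Cl2, rt
Reagents that add atoms: none
Why: Oxidation of the propargylic alcohol gives the α′-hydroxy ynone, whose tertiary C10 hydroxyl adds to C3 in a gold-catalysed transannular 5-endo-dig oxa-Michael cycloisomerisation that forms the 3(2H)-furanone and leaves C10 (S), the Z C4=C5 alkene and all other centres unchanged.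

## Compound list

1 | (2S)-2-hydroxy-2-methylbutanedioic acid, (S)-citramalic acid | OC(=O)C[C@](C(=O)O)(C)O | starting material
2 | (2S)-2-methylbutane-1,2,4-triol | OCC[C@](CO)(C)O | intermediate
3 | 2-[(4S)-2,2,4-trimethyl-1,3-dioxolan-4-yl]ethan-1-ol | OCC[C@]1(COC(C)(C)O1)C | intermediate
4 | 2-[(4S)-2,2,4-trimethyl-1,3-dioxolan-4-yl]acetaldehyde | O=CC[C@]1(COC(C)(C)O1)C | intermediate
5 | methyl 2-(bromomethyl)prop-2-enoate | C=C(CBr)C(=O)OC | starting material
6 | methyl (4R)-2-methylidene-4-[(trimethylsilyl)oxy]-5-[(4S)-2,2,4-trimethyl-1,3-dioxolan-4-yl]pentanoate | C=C(C[C@@H](O[Si](C)(C)C)C[C@]1(COC(C)(C)O1)C)C(=O)OC | intermediate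
7 | methyl (4R)-4-hydroxy-2-methylidene-5-[(4S)-2,2,4-trimethyl-1,3-dioxolan-4-yl]pentanoate | C=C(C[C@@H](O)C[C@]1(COC(C)(C)O1)C)C(=O)OC | intermediate
8 | (5R)-3-methylidene-5-{[(4S)-2,2,4-trimethyl-1,3-dioxolan-4-yl]methyl}oxolan-2-one | C=C1C(=O)O[C@H](C1)C[C@]2(COC(C)(C)O2)C | intermediate
9 | (5S)-3-bromo-3-(bromomethyl)-5-{[(4S)-2,2,4-trimethyl-1,3-dioxolan-4-yl]methyl}oxolan-2-one (both C3 epimers) | O=C1O[C@H](CC1(Br)CBr)C[C@]2(COC(C)(C)O2)C | intermediate
10 | (5S)-3-(bromomethyl)-5-{[(4S)-2,2,4-trimethyl-1,3-dioxolan-4-yl]methyl}furan-2(5H)-one | O=C1O[C@H](C=C1CBr)C[C@]2(COC(C)(C)O2)C | intermediate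
11 | (2Z)-3-methylpent-2-en-4-yn-1-ol | OC/C=C(/C)C#C | starting material
12 | (2Z)-3-methylpent-2-en-4-ynal | O=C/C=C(/C)C#C | intermediate
13 | (4R,5S)-3-methylidene-4-{(1S,2Z)-3-methyl-1-[(trimethylsilyl)oxy]pent-2-en-4-yn-1-yl}-5-{[(4S)-2,2,4-trimethyl-1,3-dioxolan-4-yl]methyl}oxolan-2-one | C=C1C(=O)O[C@@H](C[C@]2(COC(C)(C)O2)C)[C@@H]1[C@@H](O[Si](C)(C)C)/C=C(/C)C#C | intermediate
14 | (4S,5S)-4-[(1S,2Z)-1-hydroxy-3-methylpent-2-en-4-yn-1-yl]-3-methylidene-5-{[(4S)-2,2,4-trimethyl-1,3-dioxolan-4-yl]methyl}oxolan-2-one | C=C1C(=O)O[C@@H](C[C@]2(COC(C)(C)O2)C)[C@@H]1[C@@H](O)/C=C(/C)C#C | intermediate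
15 | (2E)-2-methylbut-2-enoyl chloride, tigloyl chloride | C/C=C(\C)C(=O)Cl | starting material
16 | (1S,2Z)-3-methyl-1-[(2S,3R)-4-methylidene-5-oxo-2-{[(4S)-2,2,4-trimethyl-1,3-dioxolan-4-yl]methyl}oxolan-3-yl]pent-2-en-4-yn-1-yl (2E)-2-methylbut-2-enoate | C=C1C(=O)O[C@@H](C[C@]2(COC(C)(C)O2)C)[C@@H]1[C@@H](OC(=O)/C(C)=C/C)/C=C(/C)C#C | intermediate
17 | (1S,2Z)-5-iodo-3-methyl-1-[(2S,3R)-4-methylidene-5-oxo-2-{[(4S)-2,2,4-trimethyl-1,3-dioxolan-4-yl]methyl}oxolan-3-yl]pent-2-en-4-yn-1-yl (2E)-2-methylbut-2-enoate | C=C1C(=O)O[C@@H](C[C@]2(COC(C)(C)O2)C)[C@@H]1[C@@H](OC(=O)/C(C)=C/C)/C=C(/C)C#CI | intermediate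
18 | (1S,2Z)-1-{(2S,3R)-2-[(2S)-2,3-dihydroxy-2-methylpropyl]-4-methylidene-5-oxooxolan-3-yl}-5-iodo-3-methylpent-2-en-4-yn-1-yl (2E)-2-methylbut-2-enoate | C=C1C(=O)O[C@@H](C[C@](CO)(C)O)[C@@H]1[C@@H](OC(=O)/C(C)=C/C)/C=C(/C)C#CI | intermediate
19 | (1S,2Z)-1-{(2S,3R)-2-[(2S)-2-hydroxy-2-methyl-3-oxopropyl]-4-methylidene-5-oxooxolan-3-yl}-5-iodo-3-methylpent-2-en-4-yn-1-yl (2E)-2-methylbut-2-enoate | C=C1C(=O)O[C@@H](C[C@](C=O)(C)O)[C@@H]1[C@@H](OC(=O)/C(C)=C/C)/C=C(/C)C#CI | intermediate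
20 | (4Z,6S,7R,8S,10S)-1,10-dihydroxy-6-[(2E)-2-methylbut-2-enoyloxy]germacra-4,11(13)-dien-2-yn-12,8-olide (both C1 epimers; ten-membered carbocycle with C2≡C3, trans-fused α-methylene lactone) | C=C1C(=O)O[C@H]2C[C@](C)(O)C(O)C#C/C(C)=C\[C@H](OC(=O)/C(C)=C/C)[C@H]12 | intermediate
21 | (4Z,6S,7R,8S,10S)-10-hydroxy-6-[(2E)-2-methylbut-2-enoyloxy]-1-oxogermacra-4,11(13)-dien-2-yn-12,8-olide | C=C1C(=O)O[C@H]2C[C@](C)(O)C(=O)C#C/C(C)=C\[C@H](OC(=O)/C(C)=C/C)[C@H]12 | intermediate
22 | (4Z,6S,7R,8S,10S)-3,10-epoxy-6-[(2E)-2-methylbut-2-enoyloxy]-1-oxogermacra-2,4,11(13)-trien-12,8-olide, CNP0293168.2 | C=C1C(=O)O[C@H]2C[C@]3(C)OC(=CC3=O)/C(C)=C\[C@H](OC(=O)/C(C)=C/C)[C@H]12 | target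

## Step count and risks

Total step count: 13. Longest linear sequence: 12 steps (steps 1–5 and 7–13, from 1 to 22); step 6 is a one-step side branch.

Steps most likely to fail:

Step 5. The dehydrobromination of dibromide 9 may instead remove a hydrogen from the CH2Br group and give the exocyclic vinyl bromide. The fallback sets out from 8 and returns to the route at 14. PhSeCl (CH2Cl2, rt) adds across the exocyclic alkene, selenium to C11 and chloride to C13, to give (5S)-3-(chloromethyl)-3-(phenylselanyl)-5-{[(4S)-2,2,4-trimethyl-1,3-dioxolan-4-yl]methyl}oxolan-2-one F1. Oxidation with H2O2/pyridine at 0 °C gives the selenoxide, whose syn-elimination runs away from the chlorine-bearing carbon and furnishes (5S)-3-(chloromethyl)-5-{[(4S)-2,2,4-trimethyl-1,3-dioxolan-4-yl]methyl}furan-2(5H)-one F2. F2 is then used in place of 10 under the conditions of step 7 (NaI, 20 mol %, added) and gives 14.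

Step 7 (the proposed new step). The open transition state and hence the syn outcome are unproven for this 2-carbonyl-substituted cyclic allyl unit; the enal may also undergo pinacol coupling, or the allyl unit may react at C13. The fallback uses known chemistry, sets out from 10 and 12, and returns at 16. Stoichiometric CrCl2 in THF at rt (closed chair transition state) gives the anti adduct (4S,5S)-4-[(1R,2Z)-1-hydroxy-3-methylpent-2-en-4-yn-1-yl]-3-methylidene-5-{[(4S)-2,2,4-trimethyl-1,3-dioxolan-4-yl]methyl}oxolan-2-one F3, the C6 epimer of 14. A Mitsunobu esterification of F3 with (2E)-2-methylbut-2-enoic acid (PPh3, diisopropyl azodicarboxylate, toluene, 0 °C → rt) inverts C6 and gives tiglate 16 directly.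

Step 12. Closing a strained ten-membered enyne ring is demanding, and the free tertiary hydroxyl may protonate the alkynylchromium. The fallback sets out from 16, skips the iodination, and returns at 20. Hydrolysis of the acetonide of 16 (AcOH/H2O 4:1, 40 °C) gives (1S,2Z)-1-{(2S,3R)-2-[(2S)-2,3-dihydroxy-2-methylpropyl]-4-methylidene-5-oxooxolan-3-yl}-3-methylpent-2-en-4-yn-1-yl (2E)-2-methylbut-2-enoate F4. Oxidation with 2-iodoxybenzoic acid gives (1S,2Z)-1-{(2S,3R)-2-[(2S)-2-hydroxy-2-methyl-3-oxopropyl]-4-methylidene-5-oxooxolan-3-yl}-3-methylpent-2-en-4-yn-1-yl (2E)-2-methylbut-2-enoate F5. The terminal alkyne of F5 is then metalated in situ as its zinc acetylide (Zn(OTf)2, Et3N, toluene, 60 °C, high dilution) and adds to the aldehyde to give 20.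

## Further compounds

F1 | step 5 | (5S)-3-(chloromethyl)-3-(phenylselanyl)-5-{[(4S)-2,2,4-trimethyl-1,3-dioxolan-4-yl]methyl}oxolan-2-one (both C3 epimers) | O=C1O[C@H](CC1(CCl)[Se]c3ccccc3)C[C@]2(COC(C)(C)O2)C
F2 | step 5 | (5S)-3-(chloromethyl)-5-{[(4S)-2,2,4-trimethyl-1,3-dioxolan-4-yl]methyl}furan-2(5H)-one | O=C1O[C@H](C=C1CCl)C[C@]2(COC(C)(C)O2)C
F3 | step 7 | (4S,5S)-4-[(1R,2Z)-1-hydroxy-3-methylpent-2-en-4-yn-1-yl]-3-methylidene-5-{[(4S)-2,2,4-trimethyl-1,3-dioxolan-4-yl]methyl}oxolan-2-one | C=C1C(=O)O[C@@H](C[C@]2(COC(C)(C)O2)C)[C@@H]1[C@H](O)/C=C(/C)C#C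
F4 | step 12 | (1S,2Z)-1-{(2S,3R)-2-[(2S)-2,3-dihydroxy-2-methylpropyl]-4-methylidene-5-oxooxolan-3-yl}-3-methylpent-2-en-4-yn-1-yl (2E)-2-methylbut-2-enoate | C=C1C(=O)O[C@@H](C[C@](CO)(C)O)[C@@H]1[C@@H](OC(=O)/C(C)=C/C)/C=C(/C)C#C
F5 | step 12 | (1S,2Z)-1-{(2S,3R)-2-[(2S)-2-hydroxy-2-methyl-3-oxopropyl]-4-methylidene-5-oxooxolan-3-yl}-3-methylpent-2-en-4-yn-1-yl (2E)-2-methylbut-2-enoate | C=C1C(=O)O[C@@H](C[C@](C=O)(C)O)[C@@H]1[C@@H](OC(=O)/C(C)=C/C)/C=C(/C)C#C
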